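**Retrosynthetic overview**

1. The route rests on ring A, the benzoic acid ring, being a resorcinol derivative. Its carboxyl carbon C1 sits between the oxygens at C2 (OMe) and C6 (O-aryl), the carbinol side chain is at C3, C4 and C5 carry hydrogen, and the C6 oxygen is the diaryl ether oxygen to ring B.
2. Key disconnection: ring A is cut at C1–C2, C2–C3 and C5–C6 into a diazo enone (C2 to C5 with the side chain and its stereocenter) and an aryl alkynyl ether (C6, C1, the ether oxygen and all of ring B). The two are joined by a vinylketene/ynol ether benzannulation, with C1 carrying the future acid as an acetal.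
3. The alkynyl ether comes from the ring B phenol (creosol: ortho-formylation, demethylation, selective benzylation, reduction, silylation), trichloroethylene and an orthoformate, so no aryl–oxygen coupling is needed.
4. The diazo enone comes from (R)-benzyl glycidyl ether, which supplies the only stereocenter; the 1,3-diol is carried as an acetonide.
5. Ring order: ring B is present from the start and ring A is the only ring made; the end game is O-methylation, acid unmasking, chlorite oxidation and debenzylation.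

Key step: step 15

Abbreviations used in names: ArO = 2-(benzyloxy)-6-({[tert-butyl(dimethyl)silyl]oxy}methyl)-4-methylphenoxy; Diox = (4R)-2,2,6,6-tetramethyl-1,3-dioxan-4-yl.

Remark on the chemistry: a lithium aryloxyacetylide is assumed not to react with a simple orthoformate, so it is transmetalated to magnesium and treated with the activated orthoformate PhOCH(OEt)2; the acetal is therefore carried as the diethyl acetal.

**Fragment 1: diazo enone**

Step 1
Reactants: 1 (R)-benzyl glycidyl ether; 2 isopropenylmagnesium bromide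
Product: 3 (2R)-1-(benzyloxy)-4-methylpent-4-en-2-ol
Conditions: CuI (10 mol %), THF, −30 → 0 °C; aq. NH4Cl
Reagents that add atoms: none
Why: Copper-catalysed Grignard opening of the terminal epoxide is an SN2 attack at the unsubstituted CH2, so the C–O stereocenter of 1 is untouched and 3 keeps the R configuration.

Step 2
Reactants: 3 (2R)-1-(benzyloxy)-4-methylpent-4-en-2-ol
Product: 4 (2R)-1-(benzyloxy)-4-methylpentane-2,4-diol
Conditions: Co(acac)2 (cat.), PhSiH3, O2 (1 atm), THF, rt
Reagents that add atoms: dioxygen, O=O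
Why: Mukaiyama hydration delivers a hydrogen atom to the terminal CH2 of the 1,1-disubstituted alkene and traps the tertiary radical with O2, giving the Markovnikov tertiary alcohol without touching the carbinol stereocenter or the benzyl ether.

Step 3
Reactants: 4 (2R)-1-(benzyloxy)-4-methylpentane-2,4-diol
Product: 5 (4R)-4-[(benzyloxy)methyl]-2,2,6,6-tetramethyl-1,3-dioxane
Conditions: 2-methoxypropene, PPTS (cat.), CH2Cl2, 0 °C → rt
Reagents that add atoms: 2-methoxypropene, COC(C)=C
Why: Acid-catalysed ketalisation with an enol ether closes the acetonide onto the tertiary hydroxyl as well, the ring being no more strained than an anti-1,3-diol acetonide, and no stereocenter is involved.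

Step 4
Reactants: 5 (4R)-4-[(benzyloxy)methyl]-2,2,6,6-tetramethyl-1,3-dioxane
Product: 6 [(4R)-2,2,6,6-tetramethyl-1,3-dioxan-4-yl]methanol
Conditions: H2 (1 atm), Pd/C, EtOAc, rt
Reagents that add atoms: none
Why: Hydrogenolysis of the primary alkyl benzyl ether over Pd/C is neutral, and the ketal is inert to it.

Step 5
Reactants: 6 [(4R)-2,2,6,6-tetramethyl-1,3-dioxan-4-yl]methanol
Product: 7 (4R)-2,2,6,6-tetramethyl-1,3-dioxane-4-carbaldehyde
Conditions: Dess–Martin periodinane, pyridine, CH2Cl2, 0 °C → rt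
Reagents that add atoms: none
Why: Dess–Martin oxidation under buffered conditions should give the α-alkoxy aldehyde without epimerisation; it is used at once.

Step 6
Reactants: 7 (4R)-2,2,6,6-tetramethyl-1,3-dioxane-4-carbaldehyde
Product: 8 (3E)-4-[(4R)-2,2,6,6-tetramethyl-1,3-dioxan-4-yl]but-3-en-2-one
Conditions: Ph3P=CHC(O)CH3, CH2Cl2, rt → 40 °C
Reagents that add atoms: 1-(triphenylphosphoranylidene)propan-2-one, CC(=O)C=P(c1ccccc1)(c1ccccc1)c1ccccc1
Why: Wittig olefination with the stabilised acetonyl ylide is E-selective and neutral, so the α-alkoxy stereocenter of 7 is kept.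

Step 7
Reactants: 8 (3E)-4-[(4R)-2,2,6,6-tetramethyl-1,3-dioxan-4-yl]but-3-en-2-one
Product: 10 (3E)-1-diazo-4-[(4R)-2,2,6,6-tetramethyl-1,3-dioxan-4-yl]but-3-en-2-one, via trifluoroacetyl diketone 9 (not isolated)
Conditions: LiHMDS, THF, −78 °C; CF3CO2CH2CF3; aq. NH4Cl; then MsN3, Et3N, H2O, MeCN, rt
Reagents that add atoms: 2,2,2-trifluoroethyl trifluoroacetate, O=C(OCC(F)(F)F)C(F)(F)F (trifluoroacetyl group of 9); methanesulfonyl azide, CS(=O)(=O)N=[N+]=[N-] (N2 of 10)
Why: In the detrifluoroacetylative Regitz diazo transfer, kinetic deprotonation at the methyl group and Claisen trifluoroacetylation activate that carbon for diazo transfer, and the trifluoroacetyl group leaves as the sulfonamide, so the enone is not attacked.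

**Fragment 2: aryl alkynyl ether**

Step 8
Reactants: 11 2-methoxy-4-methylphenol (creosol)
Product: 12 2-hydroxy-3-methoxy-5-methylbenzaldehyde
Conditions: MgCl2, Et3N, (CH2O)n, MeCN, reflux; aq. HCl
Reagents that add atoms: paraformaldehyde (as formaldehyde), C=O
Why: In the magnesium-mediated ortho-formylation (Casnati–Skattebøl) the magnesium phenoxide directs formaldehyde to the only free ortho position, and a second formaldehyde oxidises the benzylic alkoxide to the aldehyde.

Step 9
Reactants: 12 2-hydroxy-3-methoxy-5-methylbenzaldehyde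
Product: 13 2,3-dihydroxy-5-methylbenzaldehyde
Conditions: BBr3, CH2Cl2, −78 °C → rt; H2O
Reagents that add atoms: none
Why: BBr3 cleaves the aryl methyl ether by bromide attack on the O-methyl group of the boron complex, and the aldehyde is recovered on hydrolysis.

Step 10
Reactants: 13 2,3-dihydroxy-5-methylbenzaldehyde
Product: 14 3-(benzyloxy)-2-hydroxy-5-methylbenzaldehyde
Conditions: NaH (2.2 equiv), DMSO, rt; BnBr (1.0 equiv); aq. HCl
Reagents that add atoms: benzyl bromide, BrCc1ccccc1
Why: In this Williamson alkylation of the dianion the 2-oxide is chelated and conjugated to the formyl group, so the more nucleophilic 3-oxide takes the single equivalent of benzyl bromide.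

Step 11
Reactants: 14 3-(benzyloxy)-2-hydroxy-5-methylbenzaldehyde
Product: 15 2-(benzyloxy)-6-(hydroxymethyl)-4-methylphenol
Conditions: NaBH4, MeOH/THF, 0 °C
Reagents that add atoms: none
Why: Borohydride reduction of the aldehyde leaves the benzyl ether untouched.

Step 12
Reactants: 15 2-(benzyloxy)-6-(hydroxymethyl)-4-methylphenol
Product: 16 2-(benzyloxy)-6-({[tert-butyl(dimethyl)silyl]oxy}methyl)-4-methylphenol
Conditions: TBSCl (1.05 equiv), imidazole, CH2Cl2, 0 °C
Reagents that add atoms: tert-butyldimethylsilyl chloride, CC(C)(C)[Si](C)(C)Cl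
Why: Silylation should take the primary benzylic alcohol faster than the hindered, hydrogen-bonded 2,6-disubstituted phenol.

Step 13
Reactants: 16 2-(benzyloxy)-6-({[tert-butyl(dimethyl)silyl]oxy}methyl)-4-methylphenol; 17 trichloroethylene
Product: 19 1-(benzyloxy)-3-({[tert-butyl(dimethyl)silyl]oxy}methyl)-2-{[(E)-1,2-dichloroethenyl]oxy}-5-methylbenzene, via dichloroacetylene 18 (not isolated)
Conditions: K2CO3, DMF, 70 °C
Reagents that add atoms: none
Why: Base eliminates HCl from trichloroethylene and the phenoxide adds trans to the dichloroacetylene formed, the standard elimination–addition route to (E)-1,2-dichlorovinyl ethers.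

Step 14
Reactants: 19 1-(benzyloxy)-3-({[tert-butyl(dimethyl)silyl]oxy}methyl)-2-{[(E)-1,2-dichloroethenyl]oxy}-5-methylbenzene
Product: 22 1-(benzyloxy)-3-({[tert-butyl(dimethyl)silyl]oxy}methyl)-2-[(3,3-diethoxyprop-1-yn-1-yl)oxy]-5-methylbenzene, via lithium aryloxyacetylide 20 (not isolated), via bromomagnesium aryloxyacetylide 21 (not isolated)
Conditions: n-BuLi (2.2 equiv), THF, −78 → −40 °C; MgBr2·OEt2, −40 → 0 °C; PhOCH(OEt)2, 0 °C → rt; aq. NH4Cl
Reagents that add atoms: n-butyllithium, [Li]CCCC (lithium of 20); magnesium bromide, Br[Mg]Br (MgBr of 21); diethyl phenyl orthoformate, CCOC(OCC)Oc1ccccc1 (diethoxymethyl group of 22)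
Why: Deprotonation of the vinyl C–H, loss of chloride and chlorine–lithium exchange on the chloroalkyne give the acetylide (dichlorovinyl ether route to ynol ethers), which as its magnesium derivative displaces phenoxide from the activated orthoformate in a Bodroux–Chichibabin acetal synthesis.

**Key step and end game**

Step 15
Reactants: 10 (3E)-1-diazo-4-[(4R)-2,2,6,6-tetramethyl-1,3-dioxan-4-yl]but-3-en-2-one; 22 1-(benzyloxy)-3-({[tert-butyl(dimethyl)silyl]oxy}methyl)-2-[(3,3-diethoxyprop-1-yn-1-yl)oxy]-5-methylbenzene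
Product: 27 3-[2-(benzyloxy)-6-({[tert-butyl(dimethyl)silyl]oxy}methyl)-4-methylphenoxy]-2-(diethoxymethyl)-6-[(4R)-2,2,6,6-tetramethyl-1,3-dioxan-4-yl]phenol, via vinylketene 23 (not isolated), via vinylcyclobutenone 24 (not isolated), via dienylketene 25 (not isolated), via cyclohexadienone 26 (not isolated)
Conditions: hν (300 nm), ClCH2CH2Cl, rt, slow addition of 10 (1.3 equiv) to 22; then 80 °C
Reagents that add atoms: none
Why: Light expels N2 from 10 and the Wolff rearrangement gives vinylketene 23, whose carbonyl carbon (future C2) bonds to the acetal-bearing alkyne carbon of 22 (future C1) while its α-carbon (future C5) bonds to the aryloxy-bearing carbon (future C6) in a (2+2) cycloaddition to cyclobutenone 24. On warming, 24 opens by a 4π electrocyclic reaction to dienylketene 25, and ring A closes by a 6π electrocyclisation that forms C2–C3 and gives dienone 26, which tautomerises to phenol 27. The closest known reaction is the Danheiser benzannulation of diazo enones with alkoxy- and siloxyalkynes, of which this is the aryloxyalkyne case. The one selectivity needed is the regiochemistry of the (2+2) step, and the ynol ether sets it: donation from the ether oxygen makes the carbon remote from oxygen the nucleophile, so the acetal carbon ends between the new hydroxyl and the aryloxy group and the dioxanyl group lands on the other flank of the hydroxyl. No stereocenter is formed, since the sp3 centres of 24 and 26 disappear on aromatisation, and the dioxane stereocenter only sits next to the reacting π system, so it should be kept. The aryl group has no O-alkyl hydrogen for a retro-ene loss of ketene, so the alkynyl ether should tolerate the 80 °C stage.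

Step 16
Reactants: 27 3-(ArO)-2-(diethoxymethyl)-6-(Diox)phenol
Product: 28 (4R)-4-[4-(ArO)-3-(diethoxymethyl)-2-methoxyphenyl]-2,2,6,6-tetramethyl-1,3-dioxane
Conditions: MeI, K2CO3, DMF, rt
Reagents that add atoms: iodomethane, CI
Why: Williamson O-methylation of the phenol is run under basic conditions, to which the acetal, the ketal and the silyl ether are inert.

Step 17
Reactants: 28 (4R)-4-[4-(ArO)-3-(diethoxymethyl)-2-methoxyphenyl]-2,2,6,6-tetramethyl-1,3-dioxane
Product: 29 6-[2-(benzyloxy)-6-(hydroxymethyl)-4-methylphenoxy]-3-[(1R)-1,3-dihydroxy-3-methylbutyl]-2-methoxybenzaldehyde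
Conditions: AcOH/THF/H2O (3:1:1), rt → 35 °C
Reagents that add atoms: water, O
Why: Mild aqueous acid hydrolyses the acyclic acetal, the strained ketal and the primary silyl ether in one operation, and the liberated formyl group, ortho to both donor oxygens, lowers their ability to stabilise a benzylic cation, so the carbinol should keep its R configuration.

Step 18
Reactants: 29 6-[2-(benzyloxy)-6-(hydroxymethyl)-4-methylphenoxy]-3-[(1R)-1,3-dihydroxy-3-methylbutyl]-2-methoxybenzaldehyde
Product: 30 6-[2-(benzyloxy)-6-(hydroxymethyl)-4-methylphenoxy]-3-[(1R)-1,3-dihydroxy-3-methylbutyl]-2-methoxybenzoic acid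
Conditions: NaClO2, NaH2PO4, 2-methyl-2-butene, t-BuOH/H2O, rt
Reagents that add atoms: sodium chlorite, [Na+].[O-]Cl=O
Why: Pinnick oxidation converts the aldehyde to the acid without oxidising the alcohols, and 2-methyl-2-butene traps hypochlorous acid before it chlorinates ring B.

Step 19
Reactants: 30 6-[2-(benzyloxy)-6-(hydroxymethyl)-4-methylphenoxy]-3-[(1R)-1,3-dihydroxy-3-methylbutyl]-2-methoxybenzoic acid
Product: 31 3-[(1R)-1,3-dihydroxy-3-methylbutyl]-6-[2-hydroxy-6-(hydroxymethyl)-4-methylphenoxy]-2-methoxybenzoic acid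
Conditions: H2 (1 atm), Pd/C, EtOAc, rt, stopped at full conversion
Reagents that add atoms: none
Why: Hydrogenolysis of the aryl benzyl ether over Pd/C in a neutral aprotic solvent should be much faster than cleavage of the benzylic C–OH bonds.

**Compound list**

1 | (R)-benzyl glycidyl ether | C(OCc1ccccc1)[C@H]1CO1 | starting material
2 | isopropenylmagnesium bromide | CC(=C)[Mg]Br | starting material
3 | (2R)-1-(benzyloxy)-4-methylpent-4-en-2-ol | C(OCc1ccccc1)[C@H](O)CC(C)=C | intermediate
4 | (2R)-1-(benzyloxy)-4-methylpentane-2,4-diol | C(OCc1ccccc1)[C@H](O)CC(C)(C)O | intermediate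
5 | (4R)-4-[(benzyloxy)methyl]-2,2,6,6-tetramethyl-1,3-dioxane | C(OCc1ccccc1)[C@H]1CC(C)(C)OC(C)(C)O1 | intermediate
6 | [(4R)-2,2,6,6-tetramethyl-1,3-dioxan-4-yl]methanol | OC[C@H]1CC(C)(C)OC(C)(C)O1 | intermediate
7 | (4R)-2,2,6,6-tetramethyl-1,3-dioxane-4-carbaldehyde | O=C[C@H]1CC(C)(C)OC(C)(C)O1 | intermediate
8 | (3E)-4-[(4R)-2,2,6,6-tetramethyl-1,3-dioxan-4-yl]but-3-en-2-one | CC(=O)/C=C/[C@H]1CC(C)(C)OC(C)(C)O1 | intermediate
9 | (5E)-1,1,1-trifluoro-6-[(4R)-2,2,6,6-tetramethyl-1,3-dioxan-4-yl]hex-5-ene-2,4-dione | FC(F)(F)C(=O)CC(=O)/C=C/[C@H]1CC(C)(C)OC(C)(C)O1 | intermediate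
10 | (3E)-1-diazo-4-[(4R)-2,2,6,6-tetramethyl-1,3-dioxan-4-yl]but-3-en-2-one | [N-]=[N+]=CC(=O)/C=C/[C@H]1CC(C)(C)OC(C)(C)O1 | intermediate
11 | 2-methoxy-4-methylphenol (creosol) | COc1cc(C)ccc1O | starting material
12 | 2-hydroxy-3-methoxy-5-methylbenzaldehyde | COc1cc(C)cc(C=O)c1O | intermediate
13 | 2,3-dihydroxy-5-methylbenzaldehyde | Oc1cc(C)cc(C=O)c1O | intermediate
14 | 3-(benzyloxy)-2-hydroxy-5-methylbenzaldehyde | O=Cc1cc(C)cc(OCc2ccccc2)c1O | intermediate
15 | 2-(benzyloxy)-6-(hydroxymethyl)-4-methylphenol | OCc1cc(C)cc(OCc2ccccc2)c1O | intermediate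
16 | 2-(benzyloxy)-6-({[tert-butyl(dimethyl)silyl]oxy}methyl)-4-methylphenol | CC(C)(C)[Si](C)(C)OCc1cc(C)cc(OCc2ccccc2)c1O | intermediate
17 | trichloroethylene | ClC=C(Cl)Cl | starting material
18 | dichloroacetylene | ClC#CCl | intermediate
19 | 1-(benzyloxy)-3-({[tert-butyl(dimethyl)silyl]oxy}methyl)-2-{[(E)-1,2-dichloroethenyl]oxy}-5-methylbenzene | Cl/C=C(/Cl)Oc1c(OCc2ccccc2)cc(C)cc1CO[Si](C)(C)C(C)(C)C | intermediate
20 | [(ArO)ethynyl]lithium | [Li]C#COc1c(OCc2ccccc2)cc(C)cc1CO[Si](C)(C)C(C)(C)C | intermediate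
21 | bromo[(ArO)ethynyl]magnesium | Br[Mg]C#COc1c(OCc2ccccc2)cc(C)cc1CO[Si](C)(C)C(C)(C)C | intermediate
22 | 1-(benzyloxy)-3-({[tert-butyl(dimethyl)silyl]oxy}methyl)-2-[(3,3-diethoxyprop-1-yn-1-yl)oxy]-5-methylbenzene | CCOC(OCC)C#COc1c(OCc2ccccc2)cc(C)cc1CO[Si](C)(C)C(C)(C)C | intermediate
23 | (3E)-4-[(4R)-2,2,6,6-tetramethyl-1,3-dioxan-4-yl]buta-1,3-dien-1-one | O=C=C/C=C/[C@H]1CC(C)(C)OC(C)(C)O1 | intermediate
24 | 3-(ArO)-2-(diethoxymethyl)-4-[(E)-2-(Diox)ethenyl]cyclobut-2-en-1-one (both C4 epimers) | CCOC(OCC)C1=C(Oc2c(OCc3ccccc3)cc(C)cc2CO[Si](C)(C)C(C)(C)C)C(/C=C/[C@H]2CC(C)(C)OC(C)(C)O2)C1=O | intermediate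
25 | (3E,5E)-3-(ArO)-2-(diethoxymethyl)-6-(Diox)hexa-1,3,5-trien-1-one | CCOC(OCC)C(=C=O)/C(Oc1c(OCc2ccccc2)cc(C)cc1CO[Si](C)(C)C(C)(C)C)=C\C=C\[C@H]1CC(C)(C)OC(C)(C)O1 | intermediate
26 | 3-(ArO)-2-(diethoxymethyl)-6-(Diox)cyclohexa-2,4-dien-1-one (both C6 epimers) | CCOC(OCC)C1=C(Oc2c(OCc3ccccc3)cc(C)cc2CO[Si](C)(C)C(C)(C)C)C=CC([C@H]2CC(C)(C)OC(C)(C)O2)C1=O | intermediate
27 | 3-[2-(benzyloxy)-6-({[tert-butyl(dimethyl)silyl]oxy}methyl)-4-methylphenoxy]-2-(diethoxymethyl)-6-[(4R)-2,2,6,6-tetramethyl-1,3-dioxan-4-yl]phenol | CCOC(OCC)c1c(O)c([C@H]2CC(C)(C)OC(C)(C)O2)ccc1Oc1c(OCc2ccccc2)cc(C)cc1CO[Si](C)(C)C(C)(C)C | intermediate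
28 | (4R)-4-{4-[2-(benzyloxy)-6-({[tert-butyl(dimethyl)silyl]oxy}methyl)-4-methylphenoxy]-3-(diethoxymethyl)-2-methoxyphenyl}-2,2,6,6-tetramethyl-1,3-dioxane | CCOC(OCC)c1c(OC)c([C@H]2CC(C)(C)OC(C)(C)O2)ccc1Oc1c(OCc2ccccc2)cc(C)cc1CO[Si](C)(C)C(C)(C)C | intermediate
29 | 6-[2-(benzyloxy)-6-(hydroxymethyl)-4-methylphenoxy]-3-[(1R)-1,3-dihydroxy-3-methylbutyl]-2-methoxybenzaldehyde | O=Cc1c(OC)c([C@H](O)CC(C)(C)O)ccc1Oc1c(OCc2ccccc2)cc(C)cc1CO | intermediate
30 | 6-[2-(benzyloxy)-6-(hydroxymethyl)-4-methylphenoxy]-3-[(1R)-1,3-dihydroxy-3-methylbutyl]-2-methoxybenzoic acid | OC(=O)c1c(OC)c([C@H](O)CC(C)(C)O)ccc1Oc1c(OCc2ccccc2)cc(C)cc1CO | intermediate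
31 | 3-[(1R)-1,3-dihydroxy-3-methylbutyl]-6-[2-hydroxy-6-(hydroxymethyl)-4-methylphenoxy]-2-methoxybenzoic acid | COc1c([C@H](O)CC(C)(C)O)ccc(Oc2c(O)cc(C)cc2CO)c1C(=O)O | target

**Step count and risks**

Total step count: 19. Longest linear sequence: 12 steps (steps 8–19; steps 1–7 followed by 15–19 is equally long).

Steps most likely to fail:

1. Step 15 (benzannulation). The (2+2) capture of vinylketene 23 may be too slow, because the acetal-bearing carbon of 22 is inductively deactivated and hindered and an aryloxy group donates less than an alkoxy group. Then 23 would be lost to dimerisation and to acylation of the product phenol. The fallback introduces the C1 carbon substituent after ring A is made; it sets out from 19 and 10 and comes back at 29. Treatment of 19 with n-BuLi as in step 14 and quenching of acetylide 20 with MeOH should give the terminal ynol ether 1-(benzyloxy)-3-({[tert-butyl(dimethyl)silyl]oxy}methyl)-2-(ethynyloxy)-5-methylbenzene F1, an unhindered and more electron-rich alkyne. Irradiation with 10 and heating as in step 15 should lead through 23, the vinylcyclobutenone 3-(ArO)-4-[(E)-2-(Diox)ethenyl]cyclobut-2-en-1-one F2, the dienylketene (3E,5E)-3-(ArO)-6-(Diox)hexa-1,3,5-trien-1-one F3 and the dienone 3-(ArO)-6-(Diox)cyclohexa-2,4-dien-1-one F4 to 5-(ArO)-2-(Diox)phenol F5, in which C1 carries hydrogen. Magnesium-mediated ortho-formylation (MgCl2, Et3N, (CH2O)n, MeCN, reflux) can only attack C1, the single free ortho position of the hydroxyl, and should give 6-(ArO)-2-hydroxy-3-(Diox)benzaldehyde F6. Methylation (MeI, K2CO3, DMF) should give 6-(ArO)-2-methoxy-3-(Diox)benzaldehyde F7, and AcOH/THF/H2O as in step 17 should remove ketal and silyl ether to give 29.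

2. Step 14 (alkynyl acetal). Transfer of the diethoxymethyl group may fail, since the magnesium acetylide is a weak nucleophile and the aryloxyacetylide may decompose on warming before it displaces phenoxide from the orthoformate. The fallback makes the ynol ether C–O bond by coupling onto a three-carbon unit that already carries the acetal; it sets out from phenol 16 and comes back at alkyne 22. Dibromo-olefination of 2,2-diethoxyacetaldehyde (CBr4, PPh3, CH2Cl2, 0 °C) should give 1,1-dibromo-3,3-diethoxyprop-1-ene F8. Copper-catalysed coupling of 16 with F8 (CuI, 2,2′-bipyridine, K3PO4, toluene, 110 °C), a known route from phenols and 1,1-dibromoalkenes to 1-bromoenol ethers, should give 1-(benzyloxy)-2-{[(1Z)-1-bromo-3,3-diethoxyprop-1-en-1-yl]oxy}-3-({[tert-butyl(dimethyl)silyl]oxy}methyl)-5-methylbenzene F9. Anti dehydrobromination (KOt-Bu, THF, 0 °C) should then give 22.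

3. Step 19 (debenzylation). Over-reduction is the danger: besides the O-benzyl bond, the palladium catalyst may cleave the benzylic C–OH bonds of the ring A carbinol and of the ring B hydroxymethyl group, helped by the free carboxylic acid. The fallback debenzylates before the benzylic hydroxyls and the acid exist; it sets out from methyl ether 28 and comes back at target 31. Hydrogenolysis of 28 (H2, Pd/C, EtOAc, trace Et3N) should give 3-({[tert-butyl(dimethyl)silyl]oxy}methyl)-2-[2-(diethoxymethyl)-3-methoxy-4-(Diox)phenoxy]-5-methylphenol F10, in which both benzylic oxygens are still capped as ketal and silyl ether. AcOH/THF/H2O as in step 17 should give 3-[(1R)-1,3-dihydroxy-3-methylbutyl]-6-[2-hydroxy-6-(hydroxymethyl)-4-methylphenoxy]-2-methoxybenzaldehyde F11. Chlorite oxidation under Lindgren conditions (NaClO2, NaH2PO4, 2-methyl-2-butene in large excess, t-BuOH/H2O), which were devised for phenolic aldehydes, should then give 31.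

**Further compounds**

F1 | step 15 | 1-(benzyloxy)-3-({[tert-butyl(dimethyl)silyl]oxy}methyl)-2-(ethynyloxy)-5-methylbenzene | C#COc1c(OCc2ccccc2)cc(C)cc1CO[Si](C)(C)C(C)(C)C
F2 | step 15 | 3-(ArO)-4-[(E)-2-(Diox)ethenyl]cyclobut-2-en-1-one (both C4 epimers) | O=C1C=C(Oc2c(OCc3ccccc3)cc(C)cc2CO[Si](C)(C)C(C)(C)C)C1/C=C/[C@H]1CC(C)(C)OC(C)(C)O1
F3 | step 15 | (3E,5E)-3-(ArO)-6-(Diox)hexa-1,3,5-trien-1-one | O=C=C/C(Oc1c(OCc2ccccc2)cc(C)cc1CO[Si](C)(C)C(C)(C)C)=C\C=C\[C@H]1CC(C)(C)OC(C)(C)O1
F4 | step 15 | 3-(ArO)-6-(Diox)cyclohexa-2,4-dien-1-one (both C6 epimers) | O=C1C=C(Oc2c(OCc3ccccc3)cc(C)cc2CO[Si](C)(C)C(C)(C)C)C=CC1[C@H]1CC(C)(C)OC(C)(C)O1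
F5 | step 15 | 5-(ArO)-2-(Diox)phenol | Oc1cc(Oc2c(OCc3ccccc3)cc(C)cc2CO[Si](C)(C)C(C)(C)C)ccc1[C@H]1CC(C)(C)OC(C)(C)O1
F6 | step 15 | 6-(ArO)-2-hydroxy-3-(Diox)benzaldehyde | O=Cc1c(O)c([C@H]2CC(C)(C)OC(C)(C)O2)ccc1Oc1c(OCc2ccccc2)cc(C)cc1CO[Si](C)(C)C(C)(C)C
F7 | step 15 | 6-(ArO)-2-methoxy-3-(Diox)benzaldehyde | O=Cc1c(OC)c([C@H]2CC(C)(C)OC(C)(C)O2)ccc1Oc1c(OCc2ccccc2)cc(C)cc1CO[Si](C)(C)C(C)(C)C
F8 | step 14 | 1,1-dibromo-3,3-diethoxyprop-1-ene | CCOC(OCC)C=C(Br)Br
F9 | step 14 | 1-(benzyloxy)-2-{[(1Z)-1-bromo-3,3-diethoxyprop-1-en-1-yl]oxy}-3-({[tert-butyl(dimethyl)silyl]oxy}methyl)-5-methylbenzene | CCOC(OCC)/C=C(\Br)Oc1c(OCc2ccccc2)cc(C)cc1CO[Si](C)(C)C(C)(C)C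
F10 | step 19 | 3-({[tert-butyl(dimethyl)silyl]oxy}methyl)-2-{2-(diethoxymethyl)-3-methoxy-4-[(4R)-2,2,6,6-tetramethyl-1,3-dioxan-4-yl]phenoxy}-5-methylphenol | CCOC(OCC)c1c(OC)c([C@H]2CC(C)(C)OC(C)(C)O2)ccc1Oc1c(O)cc(C)cc1CO[Si](C)(C)C(C)(C)C
F11 | step 19 | 3-[(1R)-1,3-dihydroxy-3-methylbutyl]-6-[2-hydroxy-6-(hydroxymethyl)-4-methylphenoxy]-2-methoxybenzaldehyde | O=Cc1c(OC)c([C@H](O)CC(C)(C)O)ccc1Oc1c(O)cc(C)cc1CO
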